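The runs are simulated with made-up constants.

**Ceiling rate.** Zeta makes target at 0.00627 M d⁻¹ up to its first reading. I call this reading the ceiling rate: target made per day with 10 µM of free catalyst charged and [reagent] near 0.026 M.

common to all: free catalyst 10 µM

| charge | starting material | reagent | remark |
|---|---|---|---|
| gamma | 0.010 M | 0.026 M | run made earlier |
| zeta | 0.040 M | 0.026 M | run made earlier |
| flask | 0.020 M | 0.0260 M |  |

| run | time / d | target / % |
|---|---|---|
| gamma | 4.00 | 99.1 |
| gamma | 8.00 | 100.0 |
| gamma | 12.0 | 98.9 |
| gamma | 15.0 | 100.5 |
| zeta | 1.25 | 19.6 |
| zeta | 3.00 | 46.0 |
| zeta | 6.00 | 65.0 |
| zeta | 15.0 | 65.6 |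

(readings scatter by 1 percentage point)

- a species is counted by the starting material in it: one resting dimer counts as two
- what was read earlier has a scatter of 1 percentage point, one standard deviation
- steps that have been proposed: reagent + free catalyst -> catalyst intermediate A; starting material + catalyst intermediate A -> catalyst intermediate B; catalyst intermediate B <-> catalyst intermediate C; catalyst intermediate C -> free catalyst + target; starting material -> decomposition product; 2 catalyst intermediate B <-> resting dimer
- no earlier run changes the charge of reagent; that part of a forecast is a guess

1. apparent order in reagent when 30 % of the starting material are converted (percent change of the rate of making target for one percent more reagent charged)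
2. factor on the rate of making target when 30 % of the starting material are converted if reagent is charged twice over

**Reading zeta.** Zeta then makes 0.00603 M d⁻¹, close to the ceiling, while mean [reagent] falls from 0.0221 M to 0.0129 M. Those two intervals give an order of 0.0717. [Starting material] falls too, and each reading scatters by 1 percentage point, so I read this as small and little more. Zeta stops near 0.0260 M, about its reagent charge, so one reagent goes into each target.

**First instants.** This flask starts with zeta's catalyst and reagent but half of its starting material. I expect a rate near the ceiling.

**The middle.** At 30 % conversion this flask holds 0.0200 M of reagent, inside the span zeta covered. At the ceiling it arrives there after 0.957 d. Its [starting material] of 0.0140 M is below the 0.0216 M that zeta's reading at 3.00 d implies, so this flask may run slightly under the ceiling. I commit to an order of 0.0717, and so a factor of 1.05 for double the reagent.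

**The end.** Starting material is the limiting reagent, so this flask stops with 23.1 % of its reagent left.

**The forecast.** It gives 0.03 (0 to 0.15) and 1.02 (1 to 1.12), holding that “the rate is about zero order in reagent”; my order is higher.

**The result.** The flask gives an order of 0.026 and a factor of 1.01.

    reagent + free catalyst → catalyst intermediate A (k = 13.0 M⁻¹ s⁻¹)
    starting material + catalyst intermediate A → catalyst intermediate B (k = 1.70 M⁻¹ s⁻¹)
    catalyst intermediate B ⇌ catalyst intermediate C (K = 43.0, k = 0.0170 s⁻¹)
    catalyst intermediate C → free catalyst + target (k = 0.0560 s⁻¹)
    starting material → decomposition product (k = 6.40 × 10⁻⁹ s⁻¹)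
    2 catalyst intermediate B ⇌ resting dimer, settled at all times (K = 74000 M⁻¹)

**Ceiling again.** In this flask free catalyst stands at 2.67 % of the catalyst charged at 1.50 d. At 30 % conversion this flask's rate is 0.00553 M d⁻¹, which is 0.882 of the ceiling rate, and this flask reaches that conversion at 1.04 d against my 0.957 d. For a flask with twice the free catalyst, twice the ceiling rate gives 0.478 d, while the simulated factor of 0.582 on the time gives 0.605 d.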